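A small charge of racemization catalyst, 2.73 mM, faced 4.3 mM of added ligand in your flask (less than the ligand), so for your quick number I reckoned the exchange as a correction to a plain resolution.

all flasks: left-handed substrate 0.062 M; right-handed substrate 0.062 M; added ligand 4.3 mM

| flask | partner | racemization catalyst | remark | time |
|---|---|---|---|---|
| Monday's | 2 equiv | 6.2 mol% | run made earlier |  |
| Saturday's | 2 equiv | 9.7 mol% | run made earlier |  |
| flask | 2.00 equiv | 4.4 mol% |  | 25 min |

| run | time / min | left-handed product / % | right-handed product / % |
|---|---|---|---|
| Monday's | 2.50 | 13.7 | 5.1 |
| Monday's | 6.00 | 24.5 | 10.2 |
| Monday's | 12.0 | 33.7 | 15.2 |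
| Monday's | 30.0 | 44.1 | 22.1 |
| Saturday's | 4.00 | 19.0 | 7.6 |
| Saturday's | 10.0 | 32.4 | 13.2 |
| Saturday's | 20.0 | 43.1 | 17.7 |
| Saturday's | 30.0 | 47.6 | 20.7 |

(scatter of a reading: 0.3 percentage points)

- partner is single-handed; left-handed substrate and right-handed substrate are mirror images of each other, charged as a racemate, each of them at the stated concentration
- steps thought possible: partner -> decomposed reagent; partner + right-handed substrate -> right-handed product; racemization catalyst + added ligand <-> idle complex; left-handed substrate + racemization catalyst <-> right-handed substrate + racemization catalyst; partner + left-handed substrate -> left-handed product
- an excess is below zero if the other one leads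
- the handed part of partner does not stay in what it makes, so the products of the two hands are mirror images too

1. left-handed product and right-handed product together, in percent of the left-handed substrate and right-handed substrate charged together, at 25 min
2. excess of left-handed product over right-handed product in the product at 25 min
3. whether the exchange between left-handed substrate and right-handed substrate keeps pace with the reaction: how far the product's excess at 25 min gets from its value without exchange to its value with instant exchange (above 80% keeps pace, below 20% hardly takes part, else lags behind)

For each hand I took the fraction of its charge not yet turned into product, one minus the product's reading doubled, since the percentages count both hands together. The logarithm of the left-handed fraction over that of the right-handed fraction I called the hand index 2.98, as read from Monday's first reading. Without exchange both hands meet the same partner, however fast partner decomposes, so the index stays at this selectivity factor; exchange feeds left-handed substrate back and lifts it. Monday's last reading gave 3.66 and Saturday's 5.68, so the lift grew 3.97 times for 1.56 times the catalyst. Carrying that power law down to 4.4 mol% gave your flask an index of 3.22.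

Interpolating Monday's right-handed logarithm, sign dropped, gave 0.522 at 25 min. So I expected right-handed product at 20.3%, left-handed at 40.7%, y near 61.0% and an excess near 33.3%. The index held at 2.98 gave 31.9%, instant exchange 49.7%, so the exchange went 7.83% of the way, below 20%. The forecast said 62.2%, 32.2% and hardly takes part, on the ground “so little is free”, its y above mine and its excess below mine.

The flask gave 63.0%, 32.0% and hardly takes part, at 6.2% of the way.

    partner → decomposed reagent (k = 1.60 × 10⁻⁴ s⁻¹)
    partner + right-handed substrate → right-handed product (k = 0.00630 M⁻¹ s⁻¹)
    racemization catalyst + added ligand ⇌ idle complex, settled at all times (K = 11000 M⁻¹)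
    left-handed substrate + racemization catalyst ⇌ right-handed substrate + racemization catalyst, rate k4*[racemization catalyst]*[left-handed substrate] forward; the back reaction follows from the equilibrium constant (k = 0.500 M⁻¹ s⁻¹)
    partner + left-handed substrate → left-handed product (k = 0.0190 M⁻¹ s⁻¹)

In the flask at 25.0 min, idle complex held 95.0% of the catalyst charged and 5.05% stood free. The flask's index came to 3.18, a lift of 0.207 over 2.98. The neighbour charged with 0.0017 M of added ligand had 42.2% free, an index of 4.27, a lift of 1.30, and an excess of 37.9%.

The readings are simulated for an exercise, and the scatter is random.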